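**Retrosynthetic overview**

1. The ring is a cyclohexa-2,5-dienone: C1 (allyl-bearing), C2 (=CH), C3 (quaternary C–OMe), C4 (enol-ether C–OMe), C5 (=CH), C6 (C=O); the side chain is C8 (CHMe) and C7 (ArCH2). The strategy rests on the vicinal oxygenated pair C3/C4: a fully substituted carbinol carbon next to a carbonyl-level carbon, i.e. a masked tertiary α-ketol.
2. Endgame: C1=C2 by selenoxide elimination and the allyl group by enolate alkylation at C1. The vinylogous ester C4(OMe)=C5–C6=O comes from a β-keto ketal (ketal at C4, ketone at C6) by loss of methanol, and that from the O-methylated α-ketol.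
3. Key disconnection C3–C4: a carbene-catalysed intramolecular crossed benzoin of an acyclic keto aldehyde closes the only ring.
4. The keto aldehyde comes from a Weinreb amide (C8 set by auxiliary-controlled benzylation, aryl part from vanillin) and a C2–C1–C6–C5–C4 Grignard reagent (C6 from a resolved bromoethyl oxirane), followed by ozonolysis.

Key step: step 11

**Remarks**

- Atom labels C1–C8 above are used in the Why lines; systematic names use their own locants.
- The sense of induction of the triazolium catalyst for this aliphatic substrate is not established. Whichever antipode of the salt delivers the drawn C3 configuration is used.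
- Assumption: the (S,S) cobalt–salen catalyst leaves the (S)-oxirane unreacted, as it does with simple alkyl oxiranes.
- C1 is a stereocentre only in 33, 36 and 37; it is carried as a mixture and disappears in step 17.
- The descriptor of C3 changes from S (36) to R (38) only through the CIP ranking. The spatial arrangement at C3, C6 and C8 is the same in every SMILES.

**Route**

Step 1
Reactants: 1 vanillin; 2 triisopropylsilyl chloride
Product: 3 3-methoxy-4-(triisopropylsilyloxy)benzaldehyde
Conditions: imidazole, DMF, rt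
Reagents that add atoms: triisopropylsilyl chloride, CC(C)[Si](Cl)(C(C)C)C(C)C
Why: Imidazole-promoted silylation of the phenol gives an aryl silyl ether that should survive the bases, organometallics and acids used later and falls to fluoride at the end.

Step 2
Reactants: 3 3-methoxy-4-(triisopropylsilyloxy)benzaldehyde
Product: 4 [3-methoxy-4-(triisopropylsilyloxy)phenyl]methanol
Conditions: NaBH4, THF/EtOH, 0 °C
Reagents that add atoms: none
Why: Borohydride reduction of the aryl aldehyde is fast at 0 °C and leaves the hindered aryl silyl ether intact.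

Step 3
Reactants: 4 [3-methoxy-4-(triisopropylsilyloxy)phenyl]methanol; 5 carbon tetrabromide
Product: 6 4-(bromomethyl)-2-methoxy-1-(triisopropylsilyloxy)benzene
Conditions: PPh3, CBr4, CH2Cl2, 0 °C; used at once
Reagents that add atoms: carbon tetrabromide, BrC(Br)(Br)Br
Why: The Appel reaction converts the benzylic alcohol to the bromide under neutral conditions that do not touch the silyl ether.

Step 4
Reactants: 7 (S)-4-benzyl-3-propionyloxazolidin-2-one; 6 4-(bromomethyl)-2-methoxy-1-(triisopropylsilyloxy)benzene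
Product: 9 (S)-4-benzyl-3-{(2R)-3-[3-methoxy-4-(triisopropylsilyloxy)phenyl]-2-methylpropanoyl}oxazolidin-2-one, via sodium Z-enolate 8 (not isolated)
Conditions: NaN(SiMe3)2, THF, –78 °C; then 6, –78 to –40 °C
Reagents that add atoms: none
Why: Evans asymmetric alkylation: the chelated Z-enolate is shielded on one face by the benzyl group of the auxiliary, so the benzylic bromide should add to the other face and set C8 as R.

Step 5
Reactants: 9 (S)-4-benzyl-3-{(2R)-3-[3-methoxy-4-(triisopropylsilyloxy)phenyl]-2-methylpropanoyl}oxazolidin-2-one; 10 N,O-dimethylhydroxylamine hydrochloride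
Product: 11 (2R)-N-methoxy-3-[3-methoxy-4-(triisopropylsilyloxy)phenyl]-N,2-dimethylpropanamide
Conditions: AlMe3, CH2Cl2, 0 °C to rt; Rochelle-salt work-up
Reagents that add atoms: N,O-dimethylhydroxylamine hydrochloride, CNOC.Cl
Why: The aluminium amide made from AlMe3 and the amine salt attacks the exocyclic imide carbonyl (aminolysis to the Weinreb amide) and releases the auxiliary without enolising C8.

Step 6
Reactants: 12 racemic 2-(2-bromoethyl)oxirane
Product: 13 (S)-2-(2-bromoethyl)oxirane
Conditions: (S,S)-N,N'-bis(3,5-di-tert-butylsalicylidene)-1,2-cyclohexanediaminocobalt acetate (0.5 mol%), H2O (0.55 equiv), THF, 0 °C to rt; distillation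
Reagents that add atoms: none
Why: Hydrolytic kinetic resolution: the chiral salen complex of trivalent cobalt should open the (R)-oxirane with water much faster than the (S)-oxirane, which is distilled from the diol.

Step 7
Reactants: 13 (S)-2-(2-bromoethyl)oxirane; 14 vinylmagnesium bromide
Product: 15 (R)-1-bromohex-5-en-3-ol
Conditions: CuI (10 mol%), THF, –40 to –20 °C
Reagents that add atoms: vinylmagnesium bromide, C=C[Mg]Br
Why: Copper-catalysed Grignard opening of the terminal epoxide at its CH2 carbon (SN2) should outrun coupling at the primary bromide at low temperature and does not touch the carbinol centre (future C6), whose descriptor changes only through the CIP ranking.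

Step 8
Reactants: 15 (R)-1-bromohex-5-en-3-ol; 16 chlorotriethylsilane
Product: 17 (R)-[(1-bromohex-5-en-3-yl)oxy]triethylsilane
Conditions: imidazole, CH2Cl2, 0 °C
Reagents that add atoms: chlorotriethylsilane, CC[Si](Cl)(CC)CC
Why: Standard silylation; the triethylsilyl group is chosen because acidic methanol removes it later while the aryl triisopropylsilyl ether stays.

Step 9
Reactants: 17 (R)-[(1-bromohex-5-en-3-yl)oxy]triethylsilane; 11 (2R)-N-methoxy-3-[3-methoxy-4-(triisopropylsilyloxy)phenyl]-N,2-dimethylpropanamide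
Product: 19 (2R,6S)-1-[3-methoxy-4-(triisopropylsilyloxy)phenyl]-2-methyl-6-(triethylsilyloxy)non-8-en-3-one, via Grignard reagent 18 (not isolated)
Conditions: Mg, THF, rt; then 11, THF, 0 °C; aq NH4Cl
Reagents that add atoms: none
Why: Weinreb ketone synthesis: the Grignard reagent (made and used promptly so that 5-exo cyclisation of the hexenyl chain stays negligible) adds once, because the chelated tetrahedral adduct persists until work-up, and C8 is not epimerised.

Step 10
Reactants: 19 (2R,6S)-1-[3-methoxy-4-(triisopropylsilyloxy)phenyl]-2-methyl-6-(triethylsilyloxy)non-8-en-3-one; 20 ozone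
Product: 22 (3S,7R)-8-[3-methoxy-4-(triisopropylsilyloxy)phenyl]-7-methyl-6-oxo-3-(triethylsilyloxy)octanal, via ozonide 21 (not isolated)
Conditions: O3, CH2Cl2, –78 °C, Sudan Red 7B end point; then PPh3, –78 °C to rt
Reagents that add atoms: ozone, [O-][O+]=O
Why: Ozonolysis with reductive work-up cleaves the terminal alkene far faster than the arene is attacked and gives the β-silyloxy aldehyde under neutral conditions.

Step 11
Reactants: 22 (3S,7R)-8-[3-methoxy-4-(triisopropylsilyloxy)phenyl]-7-methyl-6-oxo-3-(triethylsilyloxy)octanal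
Product: 23 (2S,5S)-2-hydroxy-2-{(2R)-1-[3-methoxy-4-(triisopropylsilyloxy)phenyl]propan-2-yl}-5-(triethylsilyloxy)cyclohexan-1-one
Conditions: cis-2-phenyl-5a,10b-dihydro-4H,6H-indeno[2,1-b][1,2,4]triazolo[4,3-d][1,4]oxazin-2-ium tetrafluoroborate (20 mol%, the enantiomer that gives 23), Et3N (20 mol%), toluene (0.05 M), rt to 40 °C
Reagents that add atoms: none
Why: The triazolylidene freed by Et3N adds to the unhindered aldehyde carbon C4, proton transfer gives the enaminol (acyl-anion equivalent), its carbon attacks ketone C3, and collapse of the adduct releases the carbene and the tertiary α-ketol. The closest known reaction type is the carbene-catalysed enantioselective intramolecular aldehyde–ketone crossed benzoin that gives cyclic tertiary α-ketols. The six-membered carbocycle C3–C4–C5–C6–C1–C2 closes in a 6-exo-trig mode. The new C3 stereocentre is set by the chiral catalyst, which should deliver the acyl anion to the Re face of the ketone; Felkin–Anh induction from C8 points the same way, and the (S)-C6 silyloxy group can sit equatorial, trans to the side chain, in the chair-like transition state. The step needs the aldehyde as donor and the ketone as acceptor: the α-branched ketone cannot bind the carbene, six is the preferred ring size, dilution holds back aldehyde–aldehyde coupling, and the weak amine base should leave C8 and the β-silyloxy aldehyde untouched.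

Step 12
Reactants: 23 (2S,5S)-2-hydroxy-2-{(2R)-1-[3-methoxy-4-(triisopropylsilyloxy)phenyl]propan-2-yl}-5-(triethylsilyloxy)cyclohexan-1-one; 24 methyl trifluoromethanesulfonate
Product: 25 (2S,5S)-2-methoxy-2-{(2R)-1-[3-methoxy-4-(triisopropylsilyloxy)phenyl]propan-2-yl}-5-(triethylsilyloxy)cyclohexan-1-one
Conditions: MeOTf, 2,6-di-tert-butyl-4-methylpyridine, CH2Cl2, rt to 40 °C
Reagents that add atoms: methyl trifluoromethanesulfonate, COS(=O)(=O)C(F)(F)F
Why: O-Methylation of the hindered tertiary alcohol with a powerful methylating agent and a non-nucleophilic pyridine avoids alkoxide or enolate formation, and so α-ketol rearrangement, C-methylation and β-elimination.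

Step 13
Reactants: 25 (2S,5S)-2-methoxy-2-{(2R)-1-[3-methoxy-4-(triisopropylsilyloxy)phenyl]propan-2-yl}-5-(triethylsilyloxy)cyclohexan-1-one; 26 trimethyl orthoformate; 27 methanol
Product: 28 (1S,4S)-3,3,4-trimethoxy-4-{(2R)-1-[3-methoxy-4-(triisopropylsilyloxy)phenyl]propan-2-yl}cyclohexan-1-ol
Conditions: HC(OMe)3, MeOH, camphorsulfonic acid (10 mol%), rt to 40 °C; Et3N quench
Reagents that add atoms: trimethyl orthoformate, COC(OC)OC; methanol, CO
Why: Acid-catalysed ketalisation of the only ketone (C4), driven by the orthoformate as water scavenger, should run together with methanolysis of the alkyl triethylsilyl ether, while the aryl silyl ether is stable to acid.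

Step 14
Reactants: 28 (1S,4S)-3,3,4-trimethoxy-4-{(2R)-1-[3-methoxy-4-(triisopropylsilyloxy)phenyl]propan-2-yl}cyclohexan-1-ol
Product: 30 (4S)-3,4-dimethoxy-4-{(2R)-1-[3-methoxy-4-(triisopropylsilyloxy)phenyl]propan-2-yl}cyclohex-2-en-1-one, via β-keto ketal 29 (not isolated)
Conditions: Dess–Martin periodinane, pyridine, CH2Cl2, 0 °C to rt; then pyridinium p-toluenesulfonate (10 mol%), 4 Å sieves, toluene, 50 °C
Reagents that add atoms: none
Why: Oxidation of the C6 alcohol gives a β-keto ketal that loses methanol by β-elimination; C3 is quaternary, so the double bond can form only toward C5 and the remaining methoxy group stays on C4, which fixes the vinylogous ester regiochemistry.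

Step 15
Reactants: 30 (4S)-3,4-dimethoxy-4-{(2R)-1-[3-methoxy-4-(triisopropylsilyloxy)phenyl]propan-2-yl}cyclohex-2-en-1-one; 31 allyl bromide
Product: 33 (4S)-6-allyl-3,4-dimethoxy-4-{(2R)-1-[3-methoxy-4-(triisopropylsilyloxy)phenyl]propan-2-yl}cyclohex-2-en-1-one (both C6 epimers), via lithium enolate 32 (not isolated)
Conditions: lithium diisopropylamide, THF, –78 °C; then allyl bromide, –78 to 0 °C
Reagents that add atoms: allyl bromide, C=CCBr
Why: Stork–Danheiser alkylation: C1 is the only enolisable position of the vinylogous ester (C3 is quaternary), so kinetic deprotonation and C-allylation should occur there.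

Step 16
Reactants: 33 (4S)-6-allyl-3,4-dimethoxy-4-{(2R)-1-[3-methoxy-4-(triisopropylsilyloxy)phenyl]propan-2-yl}cyclohex-2-en-1-one; 34 benzeneselenenyl chloride
Product: 36 (4S)-6-allyl-3,4-dimethoxy-6-(phenylselanyl)-4-{(2R)-1-[3-methoxy-4-(triisopropylsilyloxy)phenyl]propan-2-yl}cyclohex-2-en-1-one, via lithium enolate 35 (not isolated)
Conditions: lithium diisopropylamide, THF, –78 to –40 °C; then PhSeCl, –78 °C
Reagents that add atoms: benzeneselenenyl chloride, Cl[Se]c1ccccc1
Why: α-Selenenylation of the fully substituted lithium enolate at C1, again the only site that can be deprotonated.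

Step 17
Reactants: 36 (4S)-6-allyl-3,4-dimethoxy-6-(phenylselanyl)-4-{(2R)-1-[3-methoxy-4-(triisopropylsilyloxy)phenyl]propan-2-yl}cyclohex-2-en-1-one
Product: 38 (4R)-2-allyl-4,5-dimethoxy-4-{(2R)-1-[3-methoxy-4-(triisopropylsilyloxy)phenyl]propan-2-yl}cyclohexa-2,5-dien-1-one, via selenoxide 37 (not isolated)
Conditions: 30% H2O2, pyridine, CH2Cl2, 0 °C to rt
Reagents that add atoms: none
Why: Selenoxide syn-elimination: α-seleno cyclohexanones normally eliminate into the ring, which gives the C1=C2 bond, and the dienone cannot aromatise because C3 is quaternary.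

Step 18
Reactants: 38 (4R)-2-allyl-4,5-dimethoxy-4-{(2R)-1-[3-methoxy-4-(triisopropylsilyloxy)phenyl]propan-2-yl}cyclohexa-2,5-dien-1-one
Product: 39 (4R)-2-allyl-4-[(2R)-1-(4-hydroxy-3-methoxyphenyl)propan-2-yl]-4,5-dimethoxycyclohexa-2,5-dien-1-one (CNP0370214.2)
Conditions: Bu4NF, AcOH, THF, 0 °C
Reagents that add atoms: none
Why: Buffered fluoride cleaves the aryl silyl ether under conditions that should not affect the enol ether, the dienone or the allyl group.

**Compound list**

1 | vanillin | COc1cc(C=O)ccc1O | starting material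
2 | triisopropylsilyl chloride | CC(C)[Si](Cl)(C(C)C)C(C)C | starting material
3 | 3-methoxy-4-(triisopropylsilyloxy)benzaldehyde | COc1cc(C=O)ccc1O[Si](C(C)C)(C(C)C)C(C)C | intermediate
4 | [3-methoxy-4-(triisopropylsilyloxy)phenyl]methanol | COc1cc(CO)ccc1O[Si](C(C)C)(C(C)C)C(C)C | intermediate
5 | carbon tetrabromide | BrC(Br)(Br)Br | starting material
6 | 4-(bromomethyl)-2-methoxy-1-(triisopropylsilyloxy)benzene | COc1cc(CBr)ccc1O[Si](C(C)C)(C(C)C)C(C)C | intermediate
7 | (S)-4-benzyl-3-propionyloxazolidin-2-one | CCC(=O)N1[C@@H](Cc2ccccc2)COC1=O | starting material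
8 | sodium (Z)-enolate of 7 | C/C=C(\O[Na])N1[C@@H](Cc2ccccc2)COC1=O | intermediate
9 | (S)-4-benzyl-3-{(2R)-3-[3-methoxy-4-(triisopropylsilyloxy)phenyl]-2-methylpropanoyl}oxazolidin-2-one | O=C([C@H](C)Cc1ccc(O[Si](C(C)C)(C(C)C)C(C)C)c(OC)c1)N1[C@@H](Cc2ccccc2)COC1=O | intermediate
10 | N,O-dimethylhydroxylamine hydrochloride | CNOC.Cl | starting material
11 | (2R)-N-methoxy-3-[3-methoxy-4-(triisopropylsilyloxy)phenyl]-N,2-dimethylpropanamide | CON(C)C(=O)[C@H](C)Cc1ccc(O[Si](C(C)C)(C(C)C)C(C)C)c(OC)c1 | intermediate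
12 | racemic 2-(2-bromoethyl)oxirane | BrCCC1CO1 | starting material
13 | (S)-2-(2-bromoethyl)oxirane | BrCC[C@H]1CO1 | intermediate
14 | vinylmagnesium bromide | C=C[Mg]Br | starting material
15 | (R)-1-bromohex-5-en-3-ol | BrCC[C@H](O)CC=C | intermediate
16 | chlorotriethylsilane | CC[Si](Cl)(CC)CC | starting material
17 | (R)-[(1-bromohex-5-en-3-yl)oxy]triethylsilane | BrCC[C@H](O[Si](CC)(CC)CC)CC=C | intermediate
18 | [(3R)-3-(triethylsilyloxy)hex-5-en-1-yl]magnesium bromide | Br[Mg]CC[C@H](O[Si](CC)(CC)CC)CC=C | intermediate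
19 | (2R,6S)-1-[3-methoxy-4-(triisopropylsilyloxy)phenyl]-2-methyl-6-(triethylsilyloxy)non-8-en-3-one | C=CC[C@@H](O[Si](CC)(CC)CC)CCC(=O)[C@H](C)Cc1ccc(O[Si](C(C)C)(C(C)C)C(C)C)c(OC)c1 | intermediate
20 | ozone | [O-][O+]=O | starting material
21 | ozonide (1,2,4-trioxolane) of 19, both epimers at the trioxolane carbon | C1OOC(C[C@@H](O[Si](CC)(CC)CC)CCC(=O)[C@H](C)Cc2ccc(O[Si](C(C)C)(C(C)C)C(C)C)c(OC)c2)O1 | intermediate
22 | (3S,7R)-8-[3-methoxy-4-(triisopropylsilyloxy)phenyl]-7-methyl-6-oxo-3-(triethylsilyloxy)octanal | O=CC[C@@H](O[Si](CC)(CC)CC)CCC(=O)[C@H](C)Cc1ccc(O[Si](C(C)C)(C(C)C)C(C)C)c(OC)c1 | intermediate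
23 | (2S,5S)-2-hydroxy-2-{(2R)-1-[3-methoxy-4-(triisopropylsilyloxy)phenyl]propan-2-yl}-5-(triethylsilyloxy)cyclohexan-1-one | O=C1C[C@@H](O[Si](CC)(CC)CC)CC[C@]1(O)[C@H](C)Cc2ccc(O[Si](C(C)C)(C(C)C)C(C)C)c(OC)c2 | intermediate
24 | methyl trifluoromethanesulfonate | COS(=O)(=O)C(F)(F)F | starting material
25 | (2S,5S)-2-methoxy-2-{(2R)-1-[3-methoxy-4-(triisopropylsilyloxy)phenyl]propan-2-yl}-5-(triethylsilyloxy)cyclohexan-1-one | O=C1C[C@@H](O[Si](CC)(CC)CC)CC[C@]1(OC)[C@H](C)Cc2ccc(O[Si](C(C)C)(C(C)C)C(C)C)c(OC)c2 | intermediate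
26 | trimethyl orthoformate | COC(OC)OC | starting material
27 | methanol | CO | starting material
28 | (1S,4S)-3,3,4-trimethoxy-4-{(2R)-1-[3-methoxy-4-(triisopropylsilyloxy)phenyl]propan-2-yl}cyclohexan-1-ol | COC1(OC)C[C@@H](O)CC[C@]1(OC)[C@H](C)Cc2ccc(O[Si](C(C)C)(C(C)C)C(C)C)c(OC)c2 | intermediate
29 | (4S)-3,3,4-trimethoxy-4-{(2R)-1-[3-methoxy-4-(triisopropylsilyloxy)phenyl]propan-2-yl}cyclohexan-1-one | COC1(OC)CC(=O)CC[C@]1(OC)[C@H](C)Cc2ccc(O[Si](C(C)C)(C(C)C)C(C)C)c(OC)c2 | intermediate
30 | (4S)-3,4-dimethoxy-4-{(2R)-1-[3-methoxy-4-(triisopropylsilyloxy)phenyl]propan-2-yl}cyclohex-2-en-1-one | O=C1CC[C@](OC)([C@H](C)Cc2ccc(O[Si](C(C)C)(C(C)C)C(C)C)c(OC)c2)C(OC)=C1 | intermediate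
31 | allyl bromide | C=CCBr | starting material
32 | lithium enolate of 30 (C6–O–Li, C6=C1) | [Li]OC1=CC[C@](OC)([C@H](C)Cc2ccc(O[Si](C(C)C)(C(C)C)C(C)C)c(OC)c2)C(OC)=C1 | intermediate
33 | (4S)-6-allyl-3,4-dimethoxy-4-{(2R)-1-[3-methoxy-4-(triisopropylsilyloxy)phenyl]propan-2-yl}cyclohex-2-en-1-one, both C6 epimers | O=C1C(CC=C)C[C@](OC)([C@H](C)Cc2ccc(O[Si](C(C)C)(C(C)C)C(C)C)c(OC)c2)C(OC)=C1 | intermediate
34 | benzeneselenenyl chloride | Cl[Se]c1ccccc1 | starting material
35 | lithium enolate of 33 | [Li]OC1=C(CC=C)C[C@](OC)([C@H](C)Cc2ccc(O[Si](C(C)C)(C(C)C)C(C)C)c(OC)c2)C(OC)=C1 | intermediate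
36 | (4S)-6-allyl-3,4-dimethoxy-6-(phenylselanyl)-4-{(2R)-1-[3-methoxy-4-(triisopropylsilyloxy)phenyl]propan-2-yl}cyclohex-2-en-1-one, both C6 epimers | O=C1C(CC=C)([Se]c3ccccc3)C[C@](OC)([C@H](C)Cc2ccc(O[Si](C(C)C)(C(C)C)C(C)C)c(OC)c2)C(OC)=C1 | intermediate
37 | selenoxide of 36 | O=C1C(CC=C)([Se](=O)c3ccccc3)C[C@](OC)([C@H](C)Cc2ccc(O[Si](C(C)C)(C(C)C)C(C)C)c(OC)c2)C(OC)=C1 | intermediate
38 | (4R)-2-allyl-4,5-dimethoxy-4-{(2R)-1-[3-methoxy-4-(triisopropylsilyloxy)phenyl]propan-2-yl}cyclohexa-2,5-dien-1-one | C=CCC1=C[C@](OC)([C@H](C)Cc2ccc(O[Si](C(C)C)(C(C)C)C(C)C)c(OC)c2)C(OC)=CC1=O | intermediate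
39 | (4R)-2-allyl-4-[(2R)-1-(4-hydroxy-3-methoxyphenyl)propan-2-yl]-4,5-dimethoxycyclohexa-2,5-dien-1-one | C=CCC1=C[C@](OC)([C@H](C)Cc2ccc(O)c(OC)c2)C(OC)=CC1=O | target

**Step count**

Total: 18 steps. Longest linear sequence: 15 steps from vanillin (steps 1–5 and 9–18); the three-step branch (steps 6–8) joins at step 9.

**Steps most likely to fail**

1. Step 11 (key step). The hindered, unactivated α-branched ketone may accept the acyl anion too slowly, so that aldehyde–aldehyde coupling or base-induced aldol closure takes over, or the facial selectivity at C3 may be poor. Fallback, setting out from 22: SmI2 (THF, t-BuOH, –78 °C) joins the two carbonyl carbons by intramolecular pinacol coupling to give the cis-diol (1S,2S,4S)-1-{(2R)-1-[3-methoxy-4-(triisopropylsilyloxy)phenyl]propan-2-yl}-4-(triethylsilyloxy)cyclohexane-1,2-diol F1, the C3 epimer being removed by chromatography. Oxidation of the secondary hydroxyl alone (SO3·pyridine, DMSO, iPr2NEt) then comes back to the route at 23.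

2. Step 13. Ketalisation next to the quaternary, methoxy-bearing C3 may stop at partial conversion, or the acid may cause loss of the C6 oxygen by β-elimination. Fallback, setting out from 25: potassium bis(trimethylsilyl)amide in THF/DMPU at –78 °C followed by MeOTf O-methylates the only possible enolate (C4=C5) to give the methyl enol ether triethyl{[(1S,4S)-3,4-dimethoxy-4-{(2R)-1-[3-methoxy-4-(triisopropylsilyloxy)phenyl]propan-2-yl}cyclohex-2-en-1-yl]oxy}silane F2. Bu4NF removes both silyl groups to give (1S,4S)-4-[(2R)-1-(4-hydroxy-3-methoxyphenyl)propan-2-yl]-3,4-dimethoxycyclohex-2-en-1-ol F3. MnO2 oxidises the allylic alcohol to (4S)-4-[(2R)-1-(4-hydroxy-3-methoxyphenyl)propan-2-yl]-3,4-dimethoxycyclohex-2-en-1-one F4, and resilylation of the phenol (triisopropylsilyl chloride, imidazole) comes back to the route at 30.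

3. Step 17. The selenoxide may eliminate toward the allylic CH2 of the side chain instead of into the ring, giving an exocyclic diene. Fallback, setting out from 30: two successive enolate brominations at C1 (LiN(SiMe3)2, then N-bromosuccinimide, each time) give (4S)-6-bromo-3,4-dimethoxy-4-{(2R)-1-[3-methoxy-4-(triisopropylsilyloxy)phenyl]propan-2-yl}cyclohex-2-en-1-one F5 and then the 6,6-dibromo compound (4S)-6,6-dibromo-3,4-dimethoxy-4-{(2R)-1-[3-methoxy-4-(triisopropylsilyloxy)phenyl]propan-2-yl}cyclohex-2-en-1-one F6. DBU removes HBr, which can leave only across C1–C2, to give (4R)-2-bromo-4,5-dimethoxy-4-{(2R)-1-[3-methoxy-4-(triisopropylsilyloxy)phenyl]propan-2-yl}cyclohexa-2,5-dien-1-one F7. Stille coupling with allyltributylstannane (Pd(PPh3)4, CuI, DMF) places the allyl group on C1 and comes back to the route at 38.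

**Further compounds**

F1 | step 11 | (1S,2S,4S)-1-{(2R)-1-[3-methoxy-4-(triisopropylsilyloxy)phenyl]propan-2-yl}-4-(triethylsilyloxy)cyclohexane-1,2-diol | O[C@H]1C[C@@H](O[Si](CC)(CC)CC)CC[C@]1(O)[C@H](C)Cc2ccc(O[Si](C(C)C)(C(C)C)C(C)C)c(OC)c2
F2 | step 13 | triethyl{[(1S,4S)-3,4-dimethoxy-4-{(2R)-1-[3-methoxy-4-(triisopropylsilyloxy)phenyl]propan-2-yl}cyclohex-2-en-1-yl]oxy}silane | COC1=C[C@@H](O[Si](CC)(CC)CC)CC[C@]1(OC)[C@H](C)Cc2ccc(O[Si](C(C)C)(C(C)C)C(C)C)c(OC)c2
F3 | step 13 | (1S,4S)-4-[(2R)-1-(4-hydroxy-3-methoxyphenyl)propan-2-yl]-3,4-dimethoxycyclohex-2-en-1-ol | COC1=C[C@@H](O)CC[C@]1(OC)[C@H](C)Cc2ccc(O)c(OC)c2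
F4 | step 13 | (4S)-4-[(2R)-1-(4-hydroxy-3-methoxyphenyl)propan-2-yl]-3,4-dimethoxycyclohex-2-en-1-one | O=C1CC[C@](OC)([C@H](C)Cc2ccc(O)c(OC)c2)C(OC)=C1
F5 | step 17 | (4S)-6-bromo-3,4-dimethoxy-4-{(2R)-1-[3-methoxy-4-(triisopropylsilyloxy)phenyl]propan-2-yl}cyclohex-2-en-1-one | O=C1C(Br)C[C@](OC)([C@H](C)Cc2ccc(O[Si](C(C)C)(C(C)C)C(C)C)c(OC)c2)C(OC)=C1
F6 | step 17 | (4S)-6,6-dibromo-3,4-dimethoxy-4-{(2R)-1-[3-methoxy-4-(triisopropylsilyloxy)phenyl]propan-2-yl}cyclohex-2-en-1-one | O=C1C(Br)(Br)C[C@](OC)([C@H](C)Cc2ccc(O[Si](C(C)C)(C(C)C)C(C)C)c(OC)c2)C(OC)=C1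
F7 | step 17 | (4R)-2-bromo-4,5-dimethoxy-4-{(2R)-1-[3-methoxy-4-(triisopropylsilyloxy)phenyl]propan-2-yl}cyclohexa-2,5-dien-1-one | BrC1=C[C@](OC)([C@H](C)Cc2ccc(O[Si](C(C)C)(C(C)C)C(C)C)c(OC)c2)C(OC)=CC1=O
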